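**Plan**

1. Numbering: C1H2–O2–C3H(Ar)–C3a(OH)–C4H2–O5–C6H(Ar)–C6aH, Ar = 3,4-dimethoxyphenyl; ring 1 = C1/O2/C3/C3a/C6a, ring 2 = C3a/C4/O5/C6/C6a.
2. Retrosynthesis cuts C4–O5 first (ether closure of ring 2), then C3–C3a (C3 goes back onto the oxygen of C3a, so ring 1 becomes a six-membered 2-aryl-1,3-dioxane), then the two acetal C3–O bonds (second veratraldehyde), then C6–C6a (aldol).
3. Enabling feature: C3 is at the aldehyde level (bonded to O2 and aryl) and sits on the carbinol carbon C3a, so O2, C3, the C3a oxygen, C3a, C6a and C1 are a latent veratrylidene acetal whose acetal carbon can move from O to C.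
4. Forward: syn-aldol (C6, C6a) → diol ester → 1,3-dioxane → ring contraction to ring 1 (makes C3–C3a and the tertiary C3a–O) → ring 2 by intramolecular etherification, which gives the trans ring fusion.
5. Stereochemistry: C6 and C6a from the (R)-4-benzyloxazolidinone; C3a (relative to C6a) from allylic 1,3-strain in the ketene acetal; C3 from the facial course of the oxocarbenium recombination; the last closure forms only a CH2–O bond.

Key step: step 7

Remark on the target: read literally, the SMILES has C6a–H and C3a–OH on opposite faces, so the dioxabicyclo[3.3.0]octane is trans-fused (not the cis-fused gmelinol skeleton); ring 1 then carries aryl (C3), OH (C3a) and the C6 side chain (C6a) all cis, and the route is built for this isomer.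

Step 1
Reactants: 1 4-tert-butoxy-4-oxobutanoic acid (mono-tert-butyl succinate); 2 (R)-4-benzyl-1,3-oxazolidin-2-one
Product: 4 tert-butyl 4-[(4R)-4-benzyl-2-oxo-1,3-oxazolidin-3-yl]-4-oxobutanoate, via pivalic mixed anhydride 3 (not isolated)
Conditions: PivCl, Et3N, THF, −20 °C; then 2, LiCl, −20 °C → rt
Reagents that add atoms: none
Why: N-acylation of the oxazolidinone through the mixed anhydride should give the imide; no stereocentre is formed.

Step 2
Reactants: 4 tert-butyl 4-[(4R)-4-benzyl-2-oxo-1,3-oxazolidin-3-yl]-4-oxobutanoate; 5 3,4-dimethoxybenzaldehyde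
Product: 7 tert-butyl (3R,4R)-3-{[(4R)-4-benzyl-2-oxo-1,3-oxazolidin-3-yl]carbonyl}-4-(3,4-dimethoxyphenyl)-4-hydroxybutanoate, via dibutylboron Z-enolate 6 (not isolated)
Conditions: Bu2BOTf, iPr2NEt, CH2Cl2, 0 °C; then 5, −78 → 0 °C; pH 7 buffer, MeOH, H2O2
Reagents that add atoms: none
Why: Evans syn-aldol reaction: the Z-boron enolate of the imide (not of the ester) reacts through a chair transition state in which the (R)-benzyl group shields one enolate face, which should set both new stereocentres as (3R,4R).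

Step 3
Reactants: 7 the aldol adduct
Product: 8 tert-butyl (3R,4R)-3-{[(4R)-4-benzyl-2-oxo-1,3-oxazolidin-3-yl]carbonyl}-4-[(tert-butyldimethylsilyl)oxy]-4-(3,4-dimethoxyphenyl)butanoate
Conditions: TBSOTf, 2,6-lutidine, CH2Cl2, −78 → 0 °C
Reagents that add atoms: tert-butyldimethylsilyl trifluoromethanesulfonate CC(C)(C)[Si](C)(C)OS(=O)(=O)C(F)(F)F
Why: Silylation of the secondary alcohol with a silyl triflate blocks lactonisation onto the ester and masks the benzylic oxygen until step 10.

Step 4
Reactants: 8 the silyl ether imide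
Product: 9 tert-butyl (3S,4R)-4-[(tert-butyldimethylsilyl)oxy]-4-(3,4-dimethoxyphenyl)-3-(hydroxymethyl)butanoate
Conditions: LiBH4, MeOH (1 equiv), THF, 0 °C
Reagents that add atoms: none
Why: Reductive cleavage of the N-acyloxazolidinone by LiBH4 should give the primary alcohol and the free auxiliary while the tert-butyl ester and the silyl ether stay intact.

Step 5
Reactants: 9 the primary alcohol
Product: 11 tert-butyl (3R,4R)-4-[(tert-butyldimethylsilyl)oxy]-4-(3,4-dimethoxyphenyl)-2-hydroxy-3-(hydroxymethyl)butanoate (both C-2 epimers), via dipotassium dianion 10 (not isolated)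
Conditions: KN(SiMe3)2 (2.3 equiv), THF, −78 °C; then 2-(phenylsulfonyl)-3-phenyloxaziridine, −78 °C; AcOH
Reagents that add atoms: 2-(phenylsulfonyl)-3-phenyloxaziridine O=S(=O)(c1ccccc1)N1OC1c1ccccc1
Why: Enolate hydroxylation with an N-sulfonyloxaziridine on the alkoxide–ester enolate dianion; the new carbinol centre forms without control, which does not matter because it becomes trigonal again in step 7.

Step 6
Reactants: 11 the diol ester; 5 3,4-dimethoxybenzaldehyde
Product: 13 tert-butyl (5R)-5-{(R)-[(tert-butyldimethylsilyl)oxy](3,4-dimethoxyphenyl)methyl}-2-(3,4-dimethoxyphenyl)-1,3-dioxane-4-carboxylate (diastereomers at C-2 and C-4), via 3,4-dimethoxybenzaldehyde dimethyl acetal 12 (not isolated)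
Conditions: HC(OMe)3, PPTS (cat.), CH2Cl2, rt
Reagents that add atoms: none
Why: Acid-catalysed acetalisation of the 1,3-diol (through the dimethyl acetal made in the flask) should give the six-membered arylidene acetal under thermodynamic control; the acetal carbon is the future C3 and its configuration here is not carried on.

Step 7
Reactants: 13 the 2-aryl-1,3-dioxane-4-carboxylate
Product: 16 tert-butyl (2R,3R,4S)-4-{(R)-[(tert-butyldimethylsilyl)oxy](3,4-dimethoxyphenyl)methyl}-2-(3,4-dimethoxyphenyl)-3-[(triisopropylsilyl)oxy]oxolane-3-carboxylate, via lithium enolate 14 (not isolated), via triisopropylsilyl ketene acetal 15 (not isolated)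
Conditions: LiN(iPr)2, THF, −78 °C; iPr3SiOTf, −78 → −40 °C; then CH2Cl2, iPr3SiOTf (20 mol %), −78 → −30 °C
Reagents that add atoms: triisopropylsilyl trifluoromethanesulfonate CC(C)[Si](C(C)C)(C(C)C)OS(=O)(=O)C(F)(F)F
Why: Proposed new method: with the dioxane numbered O1–C2–O3–C4–C5–C6, ketene acetal 15 is a vinylogous vinyl acetal, so the silyl triflate should ionise C2–O3 to an E-oxocarbenium ion held through O1–C6–C5 beside an α-silyloxy ketene acetal, whose carbon C4 adds to C2 so that the six-membered dioxane contracts to the oxolane (net 1,2-shift of the acetal carbon from O to C, driven by formation of the ester C=O, the silyl group passing to the former ring oxygen). The closest known reaction types are the Petasis–Ferrier rearrangement and the Lewis-acid O→C ring contraction of 4,5-dihydro-1,3-dioxepins to tetrahydrofuran-3-carbaldehydes (same tethered oxocarbenium/enolate pair), the Mukaiyama addition of α-silyloxy ketene acetals to acetals, and the acetal [1,2]-Wittig rearrangement. Ring 1 is closed by C–C bond formation in a 5-(enolexo)-endo-trig mode, as in those precedents. The quaternary carbon is controlled by allylic 1,3-strain: the bulky ketene-acetal terminus forces the C5–H into the alkene plane, the CH(OTBS)Ar group then lies on the face away from the tethered cation, and bond formation on the tether face leaves the silyloxy group cis and the ester trans to that side chain. The benzylic carbon is set by the cation adding with its aryl group turned away from the ketene-acetal terminus (also the least-motion path from the acetal), which should put aryl cis to the silyloxy group. The step needs ionisation of C2–O3 and not C2–O1, secured by the enol-ether character of O3, and C- instead of O-recombination, secured because only C-attack is irreversible at low temperature.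

Step 8
Reactants: 16 the oxolane ester
Product: 17 [(2R,3S,4S)-4-{(R)-[(tert-butyldimethylsilyl)oxy](3,4-dimethoxyphenyl)methyl}-2-(3,4-dimethoxyphenyl)-3-[(triisopropylsilyl)oxy]oxolan-3-yl]methanol
Conditions: LiAlH4, THF, 0 °C → rt
Reagents that add atoms: none
Why: Hydride reduction of the hindered tert-butyl ester to the primary alcohol; silyl ethers and all stereocentres are untouched.

Step 9
Reactants: 17 the primary alcohol
Product: 18 [(2R,3S,4S)-4-{(R)-[(tert-butyldimethylsilyl)oxy](3,4-dimethoxyphenyl)methyl}-2-(3,4-dimethoxyphenyl)-3-[(triisopropylsilyl)oxy]oxolan-3-yl]methyl methanesulfonate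
Conditions: MsCl, Et3N, CH2Cl2, 0 °C
Reagents that add atoms: methanesulfonyl chloride CS(=O)(=O)Cl
Why: Sulfonylation through the sulfene pathway tolerates the neopentyl position and turns the primary hydroxyl into a leaving group; the tertiary oxygen is already blocked, so no epoxide can form.

Step 10
Reactants: 18 the mesylate
Product: 20 (3R,3aS,6R,6aS)-3,6-bis(3,4-dimethoxyphenyl)-3a-[(triisopropylsilyl)oxy]tetrahydro-1H,3H-furo[3,4-c]furan (trans-fused), via hydroxy mesylate 19 (not isolated)
Conditions: Bu4NF (1.2 equiv), THF, 0 → 45 °C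
Reagents that add atoms: none
Why: Fluoride removes the less hindered secondary silyl ether and the alkoxide closes ring 2 by intramolecular Williamson etherification (5-exo-tet SN2 at CH2, no stereocentre involved); the CH2OMs arm and the side chain are trans on ring 1, so the new ring is trans-fused, a closure known for trans-3-oxabicyclo[3.3.0]octanes, and the bulky triisopropylsilyl group should resist migration to the alkoxide.

Step 11
Reactants: 20 the silyl-protected bicycle
Product: 21 (3R,3aS,6R,6aS)-3,6-bis(3,4-dimethoxyphenyl)tetrahydro-1H,3H-furo[3,4-c]furan-3a(4H)-ol (trans-fused; the target)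
Conditions: Bu4NF (4 equiv), THF, 65 °C
Reagents that add atoms: none
Why: Fluoride cleavage of the tertiary silyl ether under basic conditions that do not ionise the benzylic ethers should free the bridgehead alcohol.

**Compound list**

1 | 4-tert-butoxy-4-oxobutanoic acid | CC(C)(C)OC(=O)CCC(=O)O | starting material
2 | (R)-4-benzyl-1,3-oxazolidin-2-one | O=C1OC[C@@H](Cc2ccccc2)N1 | starting material
3 | pivalic mixed anhydride of 1 (not isolated) | CC(C)(C)OC(=O)CCC(=O)OC(=O)C(C)(C)C | intermediate
4 | tert-butyl 4-[(4R)-4-benzyl-2-oxo-1,3-oxazolidin-3-yl]-4-oxobutanoate | CC(C)(C)OC(=O)CCC(=O)N1[C@H](Cc2ccccc2)COC1=O | intermediate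
5 | 3,4-dimethoxybenzaldehyde | COc1ccc(C=O)cc1OC | starting material
6 | dibutylboron Z-enolate of 4 (not isolated) | CCCCB(CCCC)O/C(=C\CC(=O)OC(C)(C)C)N1[C@H](Cc2ccccc2)COC1=O | intermediate
7 | tert-butyl (3R,4R)-3-{[(4R)-4-benzyl-2-oxo-1,3-oxazolidin-3-yl]carbonyl}-4-(3,4-dimethoxyphenyl)-4-hydroxybutanoate | CC(C)(C)OC(=O)C[C@@H](C(=O)N1[C@H](Cc2ccccc2)COC1=O)[C@@H](O)c1ccc(OC)c(OC)c1 | intermediate
8 | tert-butyl (3R,4R)-3-{[(4R)-4-benzyl-2-oxo-1,3-oxazolidin-3-yl]carbonyl}-4-[(tert-butyldimethylsilyl)oxy]-4-(3,4-dimethoxyphenyl)butanoate | CC(C)(C)OC(=O)C[C@@H](C(=O)N1[C@H](Cc2ccccc2)COC1=O)[C@@H](O[Si](C)(C)C(C)(C)C)c1ccc(OC)c(OC)c1 | intermediate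
9 | tert-butyl (3S,4R)-4-[(tert-butyldimethylsilyl)oxy]-4-(3,4-dimethoxyphenyl)-3-(hydroxymethyl)butanoate | CC(C)(C)OC(=O)C[C@@H](CO)[C@@H](O[Si](C)(C)C(C)(C)C)c1ccc(OC)c(OC)c1 | intermediate
10 | dipotassium alkoxide–enolate of 9 (not isolated) | CC(C)(C)OC(O[K])=C[C@@H](CO[K])[C@@H](O[Si](C)(C)C(C)(C)C)c1ccc(OC)c(OC)c1 | intermediate
11 | tert-butyl (3R,4R)-4-[(tert-butyldimethylsilyl)oxy]-4-(3,4-dimethoxyphenyl)-2-hydroxy-3-(hydroxymethyl)butanoate, both C-2 epimers | CC(C)(C)OC(=O)C(O)[C@@H](CO)[C@@H](O[Si](C)(C)C(C)(C)C)c1ccc(OC)c(OC)c1 | intermediate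
12 | 3,4-dimethoxybenzaldehyde dimethyl acetal (not isolated) | COc1ccc(C(OC)OC)cc1OC | intermediate
13 | tert-butyl (5R)-5-{(R)-[(tert-butyldimethylsilyl)oxy](3,4-dimethoxyphenyl)methyl}-2-(3,4-dimethoxyphenyl)-1,3-dioxane-4-carboxylate, diastereomers at C-2 and C-4 | CC(C)(C)OC(=O)C1OC(c2ccc(OC)c(OC)c2)OC[C@H]1[C@@H](O[Si](C)(C)C(C)(C)C)c1ccc(OC)c(OC)c1 | intermediate
14 | lithium enolate of 13 (not isolated) | CC(C)(C)OC(O[Li])=C1OC(c2ccc(OC)c(OC)c2)OC[C@H]1[C@@H](O[Si](C)(C)C(C)(C)C)c1ccc(OC)c(OC)c1 | intermediate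
15 | triisopropylsilyl ketene acetal of 13, a 4-alkylidene-2-aryl-1,3-dioxane (not isolated) | CC(C)(C)OC(O[Si](C(C)C)(C(C)C)C(C)C)=C1OC(c2ccc(OC)c(OC)c2)OC[C@H]1[C@@H](O[Si](C)(C)C(C)(C)C)c1ccc(OC)c(OC)c1 | intermediate
16 | tert-butyl (2R,3R,4S)-4-{(R)-[(tert-butyldimethylsilyl)oxy](3,4-dimethoxyphenyl)methyl}-2-(3,4-dimethoxyphenyl)-3-[(triisopropylsilyl)oxy]oxolane-3-carboxylate | COc1ccc([C@H]2OC[C@@H]([C@H](c3ccc(OC)c(OC)c3)O[Si](C)(C)C(C)(C)C)[C@]2(O[Si](C(C)C)(C(C)C)C(C)C)C(=O)OC(C)(C)C)cc1OC | intermediate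
17 | [(2R,3S,4S)-4-{(R)-[(tert-butyldimethylsilyl)oxy](3,4-dimethoxyphenyl)methyl}-2-(3,4-dimethoxyphenyl)-3-[(triisopropylsilyl)oxy]oxolan-3-yl]methanol | COc1ccc([C@H]2OC[C@@H]([C@H](c3ccc(OC)c(OC)c3)O[Si](C)(C)C(C)(C)C)[C@]2(O[Si](C(C)C)(C(C)C)C(C)C)CO)cc1OC | intermediate
18 | methanesulfonate of 17 | COc1ccc([C@H]2OC[C@@H]([C@H](c3ccc(OC)c(OC)c3)O[Si](C)(C)C(C)(C)C)[C@]2(O[Si](C(C)C)(C(C)C)C(C)C)COS(C)(=O)=O)cc1OC | intermediate
19 | hydroxy mesylate, 18 without the tert-butyldimethylsilyl group, formed as its alkoxide (not isolated) | COc1ccc([C@H]2OC[C@@H]([C@H](c3ccc(OC)c(OC)c3)O)[C@]2(O[Si](C(C)C)(C(C)C)C(C)C)COS(C)(=O)=O)cc1OC | intermediate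
20 | (3R,3aS,6R,6aS)-3,6-bis(3,4-dimethoxyphenyl)-3a-[(triisopropylsilyl)oxy]tetrahydro-1H,3H-furo[3,4-c]furan, trans-fused | COc1ccc([C@H]2OC[C@H]3[C@H](c4ccc(OC)c(OC)c4)OC[C@]23O[Si](C(C)C)(C(C)C)C(C)C)cc1OC | intermediate
21 | (3R,3aS,6R,6aS)-3,6-bis(3,4-dimethoxyphenyl)tetrahydro-1H,3H-furo[3,4-c]furan-3a(4H)-ol, trans-fused | COc1ccc([C@H]2OC[C@H]3[C@H](c4ccc(OC)c(OC)c4)OC[C@]23O)cc1OC | target

**Count and risks**

Total: 11 steps. Longest linear sequence: 11 steps (from 1; compounds 2 and 5 are bought).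

Steps most likely to fail:

1. Step 7 (the proposed new method). The ionised acetal may re-close on oxygen, the crowded quaternary centre may not form, or the oxocarbenium ion may add with poor facial selectivity at the benzylic carbon. The fallback uses known chemistry, sets out from 11 and comes back at 16. The primary hydroxyl of 11 would be silylated (Et3SiCl, imidazole, CH2Cl2, −20 °C) to the primary triethylsilyl ether F1. The α-hydroxyl would then be capped (iPr3SiOTf, 2,6-lutidine) to give the bis-silyl ether F2. The lithium enolate of F2 (LiN(iPr)2, THF, −78 °C) would be added to 5 in an intermolecular glycolate aldol reaction to give the aldol adduct F3; the aldehyde should attack the enolate face away from the CH(OTBS)Ar group for the same allylic-strain reason, and epimers at the new carbinol carbon would be separated here. Mild acid methanolysis (PPTS, MeOH, 0 °C) would free the primary alcohol to give the 1,4-diol F4. Mitsunobu cycloetherification (PPh3, DIAD, THF), which activates the primary hydroxyl and keeps the benzylic configuration, would then close ring 1 to 16.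

2. Step 10. Closure of the strained trans-fused ring may be slower than silyl migration to the alkoxide followed by epoxide formation, or slower than loss of the mesylate by other paths. The fallback sets out from 17 and comes back at 20. Alcohol 17 would be oxidised (Dess–Martin periodinane, NaHCO3, CH2Cl2) to the aldehyde F5. Ring 2 would then be closed by reductive etherification (BiBr3 cat., Et3SiH, MeCN, 0 °C): the benzylic silyl ether oxygen adds to the aldehyde and the cyclic oxocarbenium ion is reduced, which forms the C4–O5 bond by carbonyl chemistry instead of SN2 displacement.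

3. Step 5. The dianion may undergo intramolecular acyl transfer (lactonisation), or the enolate may be consumed by the sulfonimine that the oxidant leaves behind. The fallback sets out from 9 and comes back at 11. The alcohol would be silylated (Me3SiCl, Et3N, CH2Cl2) to the trimethylsilyl ether F6, and the ester converted to the trimethylsilyl ketene acetal F7 (LiN(iPr)2, Me3SiCl, THF, −78 °C). Rubottom oxidation (mCPBA, NaHCO3, CH2Cl2, 0 °C) would give the α-silyloxy ester F8, and K2CO3 in MeOH at 0 °C would remove both trimethylsilyl groups to give 11.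

Further compounds
F1 | step 7 | primary triethylsilyl ether of 11 | CC(C)(C)OC(=O)C(O)[C@@H](CO[Si](CC)(CC)CC)[C@@H](O[Si](C)(C)C(C)(C)C)c1ccc(OC)c(OC)c1
F2 | step 7 | F1 with the α-hydroxyl as triisopropylsilyl ether | CC(C)(C)OC(=O)C(O[Si](C(C)C)(C(C)C)C(C)C)[C@@H](CO[Si](CC)(CC)CC)[C@@H](O[Si](C)(C)C(C)(C)C)c1ccc(OC)c(OC)c1
F3 | step 7 | aldol adduct of F2 with 5 (open-chain precursor of 16 with primary triethylsilyl ether) | COc1ccc([C@@H](O)[C@@](O[Si](C(C)C)(C(C)C)C(C)C)(C(=O)OC(C)(C)C)[C@@H](CO[Si](CC)(CC)CC)[C@@H](O[Si](C)(C)C(C)(C)C)c2ccc(OC)c(OC)c2)cc1OC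
F4 | step 7 | 1,4-diol from F3 (primary alcohol free) | COc1ccc([C@@H](O)[C@@](O[Si](C(C)C)(C(C)C)C(C)C)(C(=O)OC(C)(C)C)[C@@H](CO)[C@@H](O[Si](C)(C)C(C)(C)C)c2ccc(OC)c(OC)c2)cc1OC
F5 | step 10 | aldehyde from 17 | COc1ccc([C@H]2OC[C@@H]([C@H](c3ccc(OC)c(OC)c3)O[Si](C)(C)C(C)(C)C)[C@]2(O[Si](C(C)C)(C(C)C)C(C)C)C=O)cc1OC
F6 | step 5 | trimethylsilyl ether of 9 | CC(C)(C)OC(=O)C[C@@H](CO[Si](C)(C)C)[C@@H](O[Si](C)(C)C(C)(C)C)c1ccc(OC)c(OC)c1
F7 | step 5 | trimethylsilyl ketene acetal of F6 | CC(C)(C)OC(O[Si](C)(C)C)=C[C@@H](CO[Si](C)(C)C)[C@@H](O[Si](C)(C)C(C)(C)C)c1ccc(OC)c(OC)c1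
F8 | step 5 | α-(trimethylsilyloxy) ester from Rubottom oxidation of F7 | CC(C)(C)OC(=O)C(O[Si](C)(C)C)[C@@H](CO[Si](C)(C)C)[C@@H](O[Si](C)(C)C(C)(C)C)c1ccc(OC)c(OC)c1
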